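- The rate of making J reads first order in L and in Z, and the pitfall is to stop there: the flasks compared reach the same conversion at different times.

    L + Z + D → Z + X (k1 = 1900 M⁻² s⁻¹)
    2 Z → Z2 (k2 = 300 M⁻¹ s⁻¹)
    2 L → L2 (k3 = 0.49 M⁻¹ s⁻¹)
    L + Z + E → Z + J (k4 = 4300 M⁻² s⁻¹)

E 0.050 M; L 0.0500 M; Z 0.10 mM; D 0.050 M

- the form that holds most of the catalyst when 5.0% of the E and D together are converted (Z / Z2)
- its share of the catalyst then
- apparent order in L when 5.0% of the E and D together are converted (percent change of the rate of making J for one percent more L charged)
- apparent order in Z when 5.0% of the E and D together are converted (percent change of the rate of making J for one percent more Z charged)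

- Each curve is replaced by its mean, taken at the midpoint of the run. E and D stand equal, so products start at 1.55 mM s⁻¹ and 5.00 mM are needed, a straight-line time of 3.23 s.
- The quantity carried is the pairing pace 0.0600 s⁻¹, one over the first half-life of Z by pairing: the other steps give Z back, so charge over cZ grows as 1 + pace × t. L has its own pace, 0.0490 s⁻¹, and also loses what turnover takes.
- With cZ, cL, E and D at their midpoint values, the mean rate is 0.779 of the starting one, so the time is 4.14 s. A second pass gives 0.744 and 4.34 s.
- The pairing clock then reads 0.260, so the catalyst rests mostly as Z, with a share of 79.4%.
- For the orders, the time is taken as inverse to each charge. More Z leaves the pairing clock unchanged, while L couples for less time, which adds 0.175: the order in Z is 1.18. More L leaves its own clock unchanged, while pairing runs for less time, which adds 0.206. The fixed 5.00 mM of L also weighs less, adding 0.138: the order in L is 1.34.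
- The forecast gives Z at 79.4%, with orders 1.39 in L and 1.22 in Z, a little above this reckoning, on the ground that “extra L or Z reaches that point sooner, leaving more catalyst active and more L unspent”.
- The simulation gives Z at 79.4%, with orders 1.4 in L and 1.2 in Z. E and D together reach that conversion in 4.33 s.
- The weak link was the rule that the time goes inverse to each charge, so it is reforged with a simulated run. The largest single effect on the order in L comes from the loss of Z into Z2: with that path taken away, the order is 1.1 against 1.4. The flask charged with twice the Z reaches the conversion in 0.474 of the time, so its pace and time give a clock of 0.246 and a reckoned free Z of 80.2%.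

(The rate constants were chosen freely; the flask was simulated.)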